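**Retrosynthetic overview**

1. Target 25 comes from silylene 24 by desilylation. 24 is cut at the C7=C8 and C7'=C8' double bonds into crocetin dialdehyde 9 (C20) and two C15 cyclogeranyl phosphonium salts, 8 (ring A) and 22 (ring B), joined by two successive Wittig reactions (8 first).
2. The ring B side chain C2'–CH2–CH=C(CH2OH)2 is made from the prenyl group of ester 14 by ozonolysis, Knoevenagel condensation with dimethyl malonate 17 and hydride reduction; the 1,3-diol is carried as a di-tert-butylsilylene.
3. The strategy rests on the end rings: each ring C1–C6 (gem-dimethyl C1, stereogenic C2 bearing a C5 allyl unit, C5=C6 double bond) is a cyclised geranyl unit alkylated at C2 by a prenyl cation. Methyl geranate 1 and prenyl alcohol 2 are therefore joined in one cascade that forms the C2–CH2 bond and the C1–C6 bond under a confined chiral acid.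
4. Ring A (C2 R) is formed in step 1 with one catalyst antipode and ring B (C2' S, the opposite spatial arrangement) in step 5 with the mirror-image catalyst; no other ring is formed.

Key step: step 1

Remark: the sense of induction of a new reaction cannot be predicted, so the acid antipode that gives (R)-6 and the one that gives (S)-14 are to be assigned by a test run.

Remark: the dimethylallyl cation is the same ion in steps 1 and 5 and differs only in its counter-anion. It is numbered once, as 3, at step 1 where it first forms, and step 5 lists only the intermediates that are new there.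

Catalyst (preparation not counted): both antipodes of a confined imidodiphosphorimidate acid. It consists of two 3,3'-bis[3,5-bis(trifluoromethyl)phenyl]-1,1'-bi-2-naphthol phosphoryl units bridged by N–H, each phosphorus carrying an =N–SO2CF3 group. Ring atoms are cited in carotenoid numbering and chain atoms of 1 in geranate numbering.

**Route**

Step 1
Reactants: 1 methyl geranate (3 equiv); 2 3-methylbut-2-en-1-ol (1 equiv, added over 8 h)
Product: 6 methyl (5R)-2,6,6-trimethyl-5-(3-methylbut-2-en-1-yl)cyclohex-1-ene-1-carboxylate, via dimethylallyl cation 3 (not isolated), via acyclic C1 carbocation 4 (not isolated), via cyclic C5 carbocation 5 (not isolated)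
Conditions: imidodiphosphorimidate acid (5 mol %, the enantiomer that delivers (R)-6), CHCl3/(CF3)2CHOH 4:1, 5 Å MS, −30 °C, slow addition of 2; then 0 °C, 2 h; Et3N quench
Reagents that add atoms: none
Why: Proposed new method: the confined acid ionises 2 with loss of water to the dimethylallyl cation 3, which stays paired with the chiral anion and adds through its unhindered CH2 end to C6 of the electron-rich isopropylidene of 1 to give the tertiary cation 4; the alpha carbon of the ester-bearing C2=C3 bond then closes onto this cation in a chair-like 6-endo-trig cyclisation to cation 5, and loss of the proton alpha to the ester, the one deprotonation the strong acid does not reverse, leaves the conjugated tetrasubstituted alkene. The closest known reaction types are proton-initiated enantioselective polyene cyclisations catalysed by confined imidodiphosphorimidate acids in fluorinated alcohols, the acid-mediated cyclisation of geranates to cyclogeranates, and acid-catalysed dehydrative allylation by allylic alcohols in (CF3)2CHOH; what is new is initiation by a carbon electrophile under counter-anion control. The single new stereocentre (ring C2, R) is set in the intermolecular C–C bond formation, when the anion pocket exposes one enantioface of the C6=C7 bond of 1 to the bound cation; the substrate has no stereocentre, so the catalyst antipode alone decides the sense. Three selectivities are needed: attack by the CH2 and not the CMe2 end of 3 (sterics, and the trisubstituted alkene is kept), attack at the isopropylidene and not the enoate (the ester deactivates C2=C3, which acts only as internal terminator), and single prenylation, secured by the excess of 1 and the slow addition of 2, which keep 6 and 2 scarce as competing nucleophiles.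

Step 2
Reactants: 6 methyl (5R)-2,6,6-trimethyl-5-(3-methylbut-2-en-1-yl)cyclohex-1-ene-1-carboxylate
Product: 7 [(5R)-2,6,6-trimethyl-5-(3-methylbut-2-en-1-yl)cyclohex-1-en-1-yl]methanol
Conditions: i-Bu2AlH (2.5 equiv), CH2Cl2, −78 → 0 °C; aq. potassium sodium tartrate
Reagents that add atoms: none
Why: i-Bu2AlH delivers hydride twice to the hindered ester carbonyl (ester reduction to the primary allylic alcohol) without touching either alkene or the remote C2 stereocentre.

Step 3
Reactants: 7 [(5R)-2,6,6-trimethyl-5-(3-methylbut-2-en-1-yl)cyclohex-1-en-1-yl]methanol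
Product: 8 {[(5R)-2,6,6-trimethyl-5-(3-methylbut-2-en-1-yl)cyclohex-1-en-1-yl]methyl}(triphenyl)phosphonium bromide
Conditions: Ph3P·HBr (1.1 equiv), MeOH, rt, 48 h, dark
Reagents that add atoms: triphenylphosphine hydrobromide, [Br-].c1ccc([PH+](c2ccccc2)c2ccccc2)cc1
Why: Standard conversion of a cyclogeranyl-type allylic alcohol into its Wittig salt: the weakly acidic phosphonium bromide activates the allylic hydroxyl, which leaves as water, and triphenylphosphine is captured at the primary allylic carbon, while the isolated prenyl alkene is not protonated by this acid at room temperature.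

Step 4
Reactants: 8 ring A phosphonium bromide; 9 crocetin dialdehyde (3 equiv)
Product: 11 (2E,4E,6E,8E,10E,12E,14E,16E)-2,6,11,15-tetramethyl-17-[(5R)-2,6,6-trimethyl-5-(3-methylbut-2-en-1-yl)cyclohex-1-en-1-yl]heptadeca-2,4,6,8,10,12,14,16-octaenal, via ring A phosphorus ylide 10 (not isolated)
Conditions: NaN(SiMe3)2, THF, −78 → 0 °C; ylide added to 9 in CH2Cl2/THF, −40 °C → rt; then I2 (2 mol %), CH2Cl2, rt, daylight
Reagents that add atoms: none
Why: Wittig olefination of one formyl group by the semistabilised allylic ylide 10, mono-olefination being enforced statistically by inverse addition to excess 9 (recovered) and the E geometry of the new C7=C8 bond being secured thermodynamically by the iodine-catalysed equilibration, since a 7Z bond clashes with the ring methyl groups.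

Step 5
Reactants: 1 methyl geranate (3 equiv); 2 3-methylbut-2-en-1-ol (1 equiv, added over 8 h)
Product: 14 methyl (5S)-2,6,6-trimethyl-5-(3-methylbut-2-en-1-yl)cyclohex-1-ene-1-carboxylate, via acyclic C1 carbocation 12 (not isolated), via cyclic C5 carbocation 13 (not isolated)
Conditions: imidodiphosphorimidate acid (5 mol %, the enantiomer that delivers (S)-14), CHCl3/(CF3)2CHOH 4:1, 5 Å MS, −30 °C, slow addition of 2; then 0 °C, 2 h; Et3N quench
Reagents that add atoms: none
Why: Proposed new method: the mirror-image acid ionises 2 with loss of water exactly as in step 1, and the same counter-anion-controlled addition of the prenyl CH2 to the isopropylidene of 1, 6-endo-trig closure of cation 12 to 13 and loss of the proton alpha to the ester follow, reasoned as in step 1 and closest to confined-acid polyene cyclisations and the acid cyclisation of geranates; the mirror-image anion exposes the opposite enantioface of C6=C7, so ring C2 is set S.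

Step 6
Reactants: 14 methyl (5S)-2,6,6-trimethyl-5-(3-methylbut-2-en-1-yl)cyclohex-1-ene-1-carboxylate
Product: 16 methyl (5S)-2,6,6-trimethyl-5-(2-oxoethyl)cyclohex-1-ene-1-carboxylate, via secondary ozonide 15 (not isolated)
Conditions: O3 (to Sudan Red 7B end point), CH2Cl2, −78 °C; then PPh3, −78 °C → rt
Reagents that add atoms: ozone, O=[O+][O-]
Why: Ozone adds much faster to the electron-rich trisubstituted side-chain alkene than to the hindered, ester-substituted tetrasubstituted ring alkene, so ozonolysis titrated to the dye end point with reductive work-up cleaves only the prenyl group; the stereocentre is beta to the new carbonyl and cannot epimerise.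

Step 7
Reactants: 16 methyl (5S)-2,6,6-trimethyl-5-(2-oxoethyl)cyclohex-1-ene-1-carboxylate; 17 dimethyl malonate
Product: 18 dimethyl 2-{2-[(1S)-3-(methoxycarbonyl)-2,2,4-trimethylcyclohex-3-en-1-yl]ethylidene}propanedioate
Conditions: TiCl4 (2 equiv), pyridine (4 equiv), THF, 0 °C → rt
Reagents that add atoms: none
Why: Knoevenagel condensation under TiCl4/pyridine activation, which works at 0 °C for enolisable aliphatic aldehydes and avoids aldol self-condensation and migration of the new double bond out of conjugation.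

Step 8
Reactants: 18 dimethyl 2-{2-[(1S)-3-(methoxycarbonyl)-2,2,4-trimethylcyclohex-3-en-1-yl]ethylidene}propanedioate
Product: 19 2-{2-[(1S)-3-(hydroxymethyl)-2,2,4-trimethylcyclohex-3-en-1-yl]ethylidene}propane-1,3-diol
Conditions: i-Bu2AlH (8 equiv), CH2Cl2, −78 → 0 °C; aq. potassium sodium tartrate
Reagents that add atoms: none
Why: Aluminium-bound carbonyls receive hydride in the 1,2-sense in a non-coordinating solvent at low temperature, so this ester reduction should convert the alkylidene malonate into the 2-alkylidenepropane-1,3-diol and the ring ester into the allylic alcohol in one operation.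

Step 9
Reactants: 19 2-{2-[(1S)-3-(hydroxymethyl)-2,2,4-trimethylcyclohex-3-en-1-yl]ethylidene}propane-1,3-diol
Product: 20 {(5S)-5-[2-(2,2-di-tert-butyl-1,3,2-dioxasilinan-5-ylidene)ethyl]-2,6,6-trimethylcyclohex-1-en-1-yl}methanol
Conditions: t-Bu2Si(OTf)2 (1.05 equiv), 2,6-lutidine (2.5 equiv), CH2Cl2, −40 → 0 °C
Reagents that add atoms: di-tert-butylsilyl bis(trifluoromethanesulfonate), CC(C)(C)[Si](OS(=O)(=O)C(F)(F)F)(OS(=O)(=O)C(F)(F)F)C(C)(C)C
Why: The bis-triflate silylates a less hindered side-chain hydroxyl first and then closes intramolecularly to the six-membered di-tert-butylsilylene (1,3-diol protection), leaving the neopentyl-like ring CH2OH free.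

Step 10
Reactants: 20 {(5S)-5-[2-(2,2-di-tert-butyl-1,3,2-dioxasilinan-5-ylidene)ethyl]-2,6,6-trimethylcyclohex-1-en-1-yl}methanol
Product: 22 ({(5S)-5-[2-(2,2-di-tert-butyl-1,3,2-dioxasilinan-5-ylidene)ethyl]-2,6,6-trimethylcyclohex-1-en-1-yl}methyl)(triphenyl)phosphonium bromide, via allylic bromide 21 (not isolated)
Conditions: CBr4 (1.3 equiv), PPh3 (3 equiv), CH2Cl2, 0 °C → rt, then 40 °C
Reagents that add atoms: triphenylphosphine, c1ccc(P(c2ccccc2)c2ccccc2)cc1; carbon tetrabromide, BrC(Br)(Br)Br
Why: Appel bromination under neutral conditions gives the primary allylic bromide by SN2 displacement of the alkoxyphosphonium group and the excess triphenylphosphine quaternises it in the same flask; these acid-free conditions spare the silylene, which the hydrobromide method of step 3 would endanger.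

Step 11
Reactants: 22 ring B phosphonium bromide (1.2 equiv); 11 C35 aldehyde
Product: 24 (all-E,2R,2'S)-2'-[2-(2,2-di-tert-butyl-1,3,2-dioxasilinan-5-ylidene)ethyl]-2-(3-methylbut-2-en-1-yl)-β,β-carotene, via ring B phosphorus ylide 23 (not isolated)
Conditions: NaN(SiMe3)2, THF, −78 → 0 °C; then 11 in CH2Cl2/THF, −40 °C → rt; then I2 (2 mol %), CH2Cl2, rt, daylight
Reagents that add atoms: none
Why: Second Wittig olefination, of the remaining formyl group of 11 by allylic ylide 23 generated with a non-nucleophilic base that does not attack silicon, followed by the same iodine-catalysed equilibration to the all-E polyene; both C2 stereocentres are remote from the reacting sites.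

Step 12
Reactants: 24 silylene-protected C50 carotenoid
Product: 25 CNP0213288.1, (all-E,2R,2'S)-2'-[4-hydroxy-3-(hydroxymethyl)but-2-en-1-yl]-2-(3-methylbut-2-en-1-yl)-β,β-carotene
Conditions: Bu4NF (4 equiv), AcOH (4 equiv), THF, 0 °C → rt, argon, dark
Reagents that add atoms: none
Why: Fluoride cleaves both Si–O bonds of the silylene (desilylation), and buffering with acetic acid keeps the medium near neutral so that the polyene and the allylic diol see neither base nor strong acid.

**Compound list**

1 | methyl geranate, methyl (2E)-3,7-dimethylocta-2,6-dienoate | COC(=O)/C=C(\C)CCC=C(C)C | starting material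
2 | 3-methylbut-2-en-1-ol | CC(C)=CCO | starting material
3 | dimethylallyl cation (3-methylbut-2-en-1-ylium, paired with the catalyst anion) | CC(C)=C[CH2+] | intermediate
4 | acyclic C1 carbocation, (2E,6R)-1-methoxy-3,7-dimethyl-6-(3-methylbut-2-en-1-yl)-1-oxooct-2-en-7-ylium | CC(C)=CC[C@@H](CC/C(C)=C/C(=O)OC)[C+](C)C | intermediate
5 | cyclic C5 carbocation, (4R)-2-(methoxycarbonyl)-1,3,3-trimethyl-4-(3-methylbut-2-en-1-yl)cyclohexan-1-ylium (C2 of this name unassigned) | CC(C)=CC[C@H]1CC[C+](C)C(C(=O)OC)C1(C)C | intermediate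
6 | methyl (5R)-2,6,6-trimethyl-5-(3-methylbut-2-en-1-yl)cyclohex-1-ene-1-carboxylate | CC(C)=CC[C@H]1CCC(C)=C(C(=O)OC)C1(C)C | intermediate
7 | [(5R)-2,6,6-trimethyl-5-(3-methylbut-2-en-1-yl)cyclohex-1-en-1-yl]methanol | CC(C)=CC[C@H]1CCC(C)=C(CO)C1(C)C | intermediate
8 | {[(5R)-2,6,6-trimethyl-5-(3-methylbut-2-en-1-yl)cyclohex-1-en-1-yl]methyl}(triphenyl)phosphonium bromide | CC(C)=CC[C@H]1CCC(C)=C(C[P+](c2ccccc2)(c2ccccc2)c2ccccc2)C1(C)C.[Br-] | intermediate
9 | crocetin dialdehyde, (all-E)-2,6,11,15-tetramethylhexadeca-2,4,6,8,10,12,14-heptaenedial | O=C/C(C)=C/C=C/C(C)=C/C=C/C=C(C)/C=C/C=C(C)/C=O | starting material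
10 | ring A phosphorus ylide, {[(5R)-2,6,6-trimethyl-5-(3-methylbut-2-en-1-yl)cyclohex-1-en-1-yl]methylidene}(triphenyl)phosphorane | CC(C)=CC[C@H]1CCC(C)=C(C=P(c2ccccc2)(c2ccccc2)c2ccccc2)C1(C)C | intermediate
11 | (2E,4E,6E,8E,10E,12E,14E,16E)-2,6,11,15-tetramethyl-17-[(5R)-2,6,6-trimethyl-5-(3-methylbut-2-en-1-yl)cyclohex-1-en-1-yl]heptadeca-2,4,6,8,10,12,14,16-octaenal | CC(C)=CC[C@H]1CCC(C)=C(/C=C/C(C)=C/C=C/C(C)=C/C=C/C=C(C)/C=C/C=C(C)/C=O)C1(C)C | intermediate
12 | acyclic C1 carbocation, (2E,6S)-1-methoxy-3,7-dimethyl-6-(3-methylbut-2-en-1-yl)-1-oxooct-2-en-7-ylium | CC(C)=CC[C@H](CC/C(C)=C/C(=O)OC)[C+](C)C | intermediate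
13 | cyclic C5 carbocation, (4S)-2-(methoxycarbonyl)-1,3,3-trimethyl-4-(3-methylbut-2-en-1-yl)cyclohexan-1-ylium (C2 of this name unassigned) | CC(C)=CC[C@@H]1CC[C+](C)C(C(=O)OC)C1(C)C | intermediate
14 | methyl (5S)-2,6,6-trimethyl-5-(3-methylbut-2-en-1-yl)cyclohex-1-ene-1-carboxylate | CC(C)=CC[C@@H]1CCC(C)=C(C(=O)OC)C1(C)C | intermediate
15 | secondary ozonide, methyl (5S)-5-[(5,5-dimethyl-1,2,4-trioxolan-3-yl)methyl]-2,6,6-trimethylcyclohex-1-ene-1-carboxylate | CC1(C)OOC(C[C@@H]2CCC(C)=C(C(=O)OC)C2(C)C)O1 | intermediate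
16 | methyl (5S)-2,6,6-trimethyl-5-(2-oxoethyl)cyclohex-1-ene-1-carboxylate | O=CC[C@@H]1CCC(C)=C(C(=O)OC)C1(C)C | intermediate
17 | dimethyl malonate | COC(=O)CC(=O)OC | starting material
18 | dimethyl 2-{2-[(1S)-3-(methoxycarbonyl)-2,2,4-trimethylcyclohex-3-en-1-yl]ethylidene}propanedioate | COC(=O)C(=CC[C@@H]1CCC(C)=C(C(=O)OC)C1(C)C)C(=O)OC | intermediate
19 | 2-{2-[(1S)-3-(hydroxymethyl)-2,2,4-trimethylcyclohex-3-en-1-yl]ethylidene}propane-1,3-diol | OCC(CO)=CC[C@@H]1CCC(C)=C(CO)C1(C)C | intermediate
20 | {(5S)-5-[2-(2,2-di-tert-butyl-1,3,2-dioxasilinan-5-ylidene)ethyl]-2,6,6-trimethylcyclohex-1-en-1-yl}methanol | CC(C)(C)[Si]1(C(C)(C)C)OCC(=CC[C@@H]2CCC(C)=C(CO)C2(C)C)CO1 | intermediate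
21 | allylic bromide, 5-{2-[(1S)-3-(bromomethyl)-2,2,4-trimethylcyclohex-3-en-1-yl]ethylidene}-2,2-di-tert-butyl-1,3,2-dioxasilinane | CC(C)(C)[Si]1(C(C)(C)C)OCC(=CC[C@@H]2CCC(C)=C(CBr)C2(C)C)CO1 | intermediate
22 | ({(5S)-5-[2-(2,2-di-tert-butyl-1,3,2-dioxasilinan-5-ylidene)ethyl]-2,6,6-trimethylcyclohex-1-en-1-yl}methyl)(triphenyl)phosphonium bromide | CC(C)(C)[Si]1(C(C)(C)C)OCC(=CC[C@@H]2CCC(C)=C(C[P+](c3ccccc3)(c3ccccc3)c3ccccc3)C2(C)C)CO1.[Br-] | intermediate
23 | ring B phosphorus ylide, ({(5S)-5-[2-(2,2-di-tert-butyl-1,3,2-dioxasilinan-5-ylidene)ethyl]-2,6,6-trimethylcyclohex-1-en-1-yl}methylidene)(triphenyl)phosphorane | CC(C)(C)[Si]1(C(C)(C)C)OCC(=CC[C@@H]2CCC(C)=C(C=P(c3ccccc3)(c3ccccc3)c3ccccc3)C2(C)C)CO1 | intermediate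
24 | (all-E,2R,2'S)-2'-[2-(2,2-di-tert-butyl-1,3,2-dioxasilinan-5-ylidene)ethyl]-2-(3-methylbut-2-en-1-yl)-β,β-carotene | CC(C)=CC[C@H]1CCC(C)=C(/C=C/C(C)=C/C=C/C(C)=C/C=C/C=C(C)/C=C/C=C(C)/C=C/C2=C(C)CC[C@@H](CC=C3CO[Si](C(C)(C)C)(C(C)(C)C)OC3)C2(C)C)C1(C)C | intermediate
25 | CNP0213288.1, (all-E,2R,2'S)-2'-[4-hydroxy-3-(hydroxymethyl)but-2-en-1-yl]-2-(3-methylbut-2-en-1-yl)-β,β-carotene | CC(C)=CC[C@H]1CCC(C)=C(/C=C/C(C)=C/C=C/C(C)=C/C=C/C=C(C)/C=C/C=C(C)/C=C/C2=C(C)CC[C@@H](CC=C(CO)CO)C2(C)C)C1(C)C | target

**Step count**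

Total: 12 steps (catalyst preparation not counted). Longest linear sequence: 8 steps (steps 5 to 12, from 1 and 2 through 14 to 25).

**Steps most likely to fail**

Step 1 (Proposed new method).
- Self-condensation of the ionised alcohol or proton-initiated cyclisation of 1 may outrun the cross-coupling.
- Enantioface discrimination in a purely hydrocarbon ion pair may be weak.
- Configuration may erode by elimination and re-protonation or by a 1,2-hydride shift at the tertiary cation.
- The ring double bond may not settle fully into conjugation.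

Fallback by known chemistry: no route compound lies before step 1, so it sets out from commercial 2,2-dimethylcyclohexane-1,3-dione F1 in place of 1 and 2 and comes back at 6. Horner–Wadsworth–Emmons mono-olefination of F1 with trimethyl phosphonoacetate (NaH, THF, reflux) should give methyl (E)-2-(2,2-dimethyl-3-oxocyclohexylidene)acetate F2. Methylation of the ketone enolate (LiN(i-Pr)2, THF, −78 °C; MeI) should give methyl (E)-2-(2,2,4-trimethyl-3-oxocyclohexylidene)acetate F3. Its only enolisable ketone position leads (KN(SiMe3)2, PhNTf2, THF) to methyl (E)-2-[2,2,4-trimethyl-3-(trifluoromethylsulfonyloxy)cyclohex-3-en-1-ylidene]acetate F4. Methoxycarbonylation (Pd(OAc)2, 1,1'-bis(diphenylphosphino)ferrocene, CO, MeOH, Et3N, DMF, 60 °C) should give methyl (5E)-5-(2-methoxy-2-oxoethylidene)-2,6,6-trimethylcyclohex-1-ene-1-carboxylate F5. Copper hydride-catalysed asymmetric conjugate reduction of the exocyclic enoate alone (Cu(OAc)2, one antipode of 2,2'-bis(di-p-tolylphosphino)-1,1'-binaphthyl, polymethylhydrosiloxane, t-BuOH, toluene) sets the stereocentre and should give methyl (5R)-5-(2-methoxy-2-oxoethyl)-2,6,6-trimethylcyclohex-1-ene-1-carboxylate F6; the hindered tetrasubstituted ring enoate is inert. i-Bu2AlH (1.1 equiv, CH2Cl2, −78 °C) reduces the unhindered ester to methyl (5R)-2,6,6-trimethyl-5-(2-oxoethyl)cyclohex-1-ene-1-carboxylate F7. Wittig reaction with Ph3P=CMe2 (from isopropyltriphenylphosphonium iodide and n-BuLi, THF) then gives 6.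

Step 5 (Proposed new method).
- The same processes as in step 1 may intervene.
- Both antipodes end up in one molecule, so any loss of enantiopurity here appears as diastereomeric carotenoids that are hard to remove.

Fallback by known chemistry: it sets out, like the one above, from commercial 2,2-dimethylcyclohexane-1,3-dione F1 and shares its intermediates up to the dienyl diester F5; it comes back at 16, so steps 5 and 6 are bypassed. Conjugate reduction of F5 with the other ligand antipode under the same copper hydride conditions should give methyl (5S)-5-(2-methoxy-2-oxoethyl)-2,6,6-trimethylcyclohex-1-ene-1-carboxylate F8. Selective reduction of its unhindered ester (i-Bu2AlH, 1.1 equiv, CH2Cl2, −78 °C) gives 16.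

Step 4.
- The hindered ylide may add sluggishly to the polyenal.
- Double olefination may compete with mono-olefination.
- Z geometry at C7=C8 may persist.

Fallback: it sets out from 7 and comes back at 11, replacing the Wittig reaction by a Julia–Kocienski olefination with a smaller sulfonyl carbanion. Mitsunobu thioetherification of 7 with 1-phenyl-1H-tetrazole-5-thiol (PPh3, diisopropyl azodicarboxylate, THF, 0 °C) should give 1-phenyl-5-({[(5R)-2,6,6-trimethyl-5-(3-methylbut-2-en-1-yl)cyclohex-1-en-1-yl]methyl}sulfanyl)-1H-tetrazole F9. Sulfur oxidation ((NH4)6Mo7O24 cat., H2O2, EtOH, 0 °C) should give 1-phenyl-5-({[(5R)-2,6,6-trimethyl-5-(3-methylbut-2-en-1-yl)cyclohex-1-en-1-yl]methyl}sulfonyl)-1H-tetrazole F10. Addition of KN(SiMe3)2 to a premixed solution of F10 and excess 9 (THF, −78 °C → rt), followed by the iodine equilibration, gives 11.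

**Further compounds**

F1 | step 1 | 2,2-dimethylcyclohexane-1,3-dione | CC1(C)C(=O)CCCC1=O
F2 | step 1 | methyl (E)-2-(2,2-dimethyl-3-oxocyclohexylidene)acetate | COC(=O)/C=C1\CCCC(=O)C1(C)C
F3 | step 1 | methyl (E)-2-(2,2,4-trimethyl-3-oxocyclohexylidene)acetate | COC(=O)/C=C1\CCC(C)C(=O)C1(C)C
F4 | step 1 | methyl (E)-2-[2,2,4-trimethyl-3-(trifluoromethylsulfonyloxy)cyclohex-3-en-1-ylidene]acetate | COC(=O)/C=C1\CCC(C)=C(OS(=O)(=O)C(F)(F)F)C1(C)C
F5 | step 1 | methyl (5E)-5-(2-methoxy-2-oxoethylidene)-2,6,6-trimethylcyclohex-1-ene-1-carboxylate | COC(=O)/C=C1\CCC(C)=C(C(=O)OC)C1(C)C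
F6 | step 1 | methyl (5R)-5-(2-methoxy-2-oxoethyl)-2,6,6-trimethylcyclohex-1-ene-1-carboxylate | COC(=O)C[C@H]1CCC(C)=C(C(=O)OC)C1(C)C
F7 | step 1 | methyl (5R)-2,6,6-trimethyl-5-(2-oxoethyl)cyclohex-1-ene-1-carboxylate | O=CC[C@H]1CCC(C)=C(C(=O)OC)C1(C)C
F8 | step 5 | methyl (5S)-5-(2-methoxy-2-oxoethyl)-2,6,6-trimethylcyclohex-1-ene-1-carboxylate | COC(=O)C[C@@H]1CCC(C)=C(C(=O)OC)C1(C)C
F9 | step 4 | 1-phenyl-5-({[(5R)-2,6,6-trimethyl-5-(3-methylbut-2-en-1-yl)cyclohex-1-en-1-yl]methyl}sulfanyl)-1H-tetrazole | CC(C)=CC[C@H]1CCC(C)=C(CSc2nnnn2-c2ccccc2)C1(C)C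
F10 | step 4 | 1-phenyl-5-({[(5R)-2,6,6-trimethyl-5-(3-methylbut-2-en-1-yl)cyclohex-1-en-1-yl]methyl}sulfonyl)-1H-tetrazole | CC(C)=CC[C@H]1CCC(C)=C(CS(=O)(=O)c2nnnn2-c2ccccc2)C1(C)C
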